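**Retrosynthetic overview**
1. Target 24 comes from keto-lactone 19 by late adjustments only: O8 desilylation and acylation, CBS reduction of the C3 ketone, and C15 desilylation.
2. Key disconnection of 19: C6–C7 and O6–C12 together. A chromium Barbier allylation/lactonization of bromo ester–aldehyde 18 closes the ten-membered carbocycle and the α-methylene-γ-lactone in one operation and sets C6 and C7.
3. The (Z)-4-oxo-enal of 18 (C3–C6 plus C15) is a masked 2,3-disubstituted furan; oxidative opening of furan 17 delivers the 4Z olefin without an olefination.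
4. The furan is attached at C2–C3 by alkylating dilithiated furan-3-ylmethanol with epoxy triflate 9. The epoxide comes from a Sharpless epoxidation, the E-olefin from a Negishi carboalumination, C8 from (S)-glycidol, and C11–C13 from methyl acrylate.
5. Ring order: epoxide first (step 4), then the ten-membered ring and the lactone together (step 11).

Assumption: atoms are located with germacrane numbering (ring C1–C10, lactone carbons C11–C13, C14 on C10, C15 on C4), and the SMILES is read as 1R,3S,6R,7R,8R,10R,4Z with a (2S)-2-methylbutanoate on O8.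

**Route**

Step 1
Reactants: 1 (S)-glycidol
Product: 2 (2R)-pent-4-yne-1,2-diol
Conditions: LiC≡CH·H2NCH2CH2NH2 (3 equiv), DMSO, 0 → 23 °C; H2O
Reagents that add atoms: lithium acetylide–ethylenediamine complex, [Li+].[C-]#C.NCCN
Why: Epoxide alkynylation: the acetylide opens the terminal epoxide carbon by SN2, so the existing stereocentre is untouched and becomes C8 (R).

Step 2
Reactants: 2 (2R)-pent-4-yne-1,2-diol
Product: 3 (4R)-4,5-bis(triethylsilyloxy)pent-1-yne
Conditions: Et3SiCl (2.4 equiv), imidazole, DMF, 0 → 23 °C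
Reagents that add atoms: chlorotriethylsilane, CC[Si](Cl)(CC)CC
Why: Standard silylation of both hydroxyls; the primary triethylsilyl ether is later the handle for direct oxidation and the secondary one blocks O8.

Step 3
Reactants: 3 (4R)-4,5-bis(triethylsilyloxy)pent-1-yne
Product: 6 (2E,5R)-3-methyl-5,6-bis(triethylsilyloxy)hex-2-en-1-ol, via alkenylalane 4 (not isolated), via lithium alanate 5 (not isolated)
Conditions: Me3Al (2.5 equiv), Cp2ZrCl2 (0.25 equiv), CH2Cl2, 0 → 23 °C; volatiles removed; n-BuLi, THF, −78 °C; (CH2O)n, −78 → 23 °C; H2O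
Reagents that add atoms: trimethylaluminium, C[Al](C)C; paraformaldehyde (as formaldehyde), C=O
Why: Negishi zirconium-catalysed carboalumination adds methyl and aluminium syn across the alkyne with the metal on the terminal carbon, and the alanate is hydroxymethylated with retention, which gives the E-trisubstituted allylic alcohol (C2, C1=C10, C14).

Step 4
Reactants: 6 (2E,5R)-3-methyl-5,6-bis(triethylsilyloxy)hex-2-en-1-ol
Product: 7 {(2R,3R)-3-[(2R)-2,3-bis(triethylsilyloxy)propyl]-3-methyloxiran-2-yl}methanol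
Conditions: Ti(OiPr)4 (10 mol %), D-(−)-diethyl tartrate (12 mol %), t-BuOOH, 4 Å MS, CH2Cl2, −20 °C
Reagents that add atoms: tert-butyl hydroperoxide, CC(C)(C)OO
Why: Sharpless asymmetric epoxidation under reagent control: the D-(−)-tartrate complex delivers oxygen to the face that gives the 2R,3R epoxy alcohol (the L-(+)-ligand gives 2S,3S with geraniol-type alcohols), which fixes C1 and C10 as the trans epoxide.

Step 5
Reactants: 7 epoxy alcohol; 8 furan-3-ylmethanol
Product: 11 [2-({(2R,3R)-3-[(2R)-2,3-bis(triethylsilyloxy)propyl]-3-methyloxiran-2-yl}methyl)furan-3-yl]methanol, via epoxy triflate 9 (not isolated), via dilithiated furanmethanol 10 (not isolated)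
Conditions: 7, n-BuLi (1.0 equiv), Et2O, −78 °C, then Tf2O; added at −78 °C to 8 + n-BuLi (2.2 equiv), THF (−78 → 0 °C, recooled); → −20 °C; H2O
Reagents that add atoms: none
Why: Alkoxide-directed C2 lithiation of the furan followed by SN2 alkylation with a primary epoxy triflate, which is displaced much faster than the trisubstituted epoxide opens, so the C2–C3 bond forms with both epoxide centres retained.

Step 6
Reactants: 11 furylmethanol
Product: 12 tert-butyl{[2-({(2R,3R)-3-[(2R)-2,3-bis(triethylsilyloxy)propyl]-3-methyloxiran-2-yl}methyl)furan-3-yl]methoxy}dimethylsilane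
Conditions: t-BuMe2SiCl, imidazole, DMF, 23 °C
Reagents that add atoms: tert-butyl(chloro)dimethylsilane, CC(C)(C)[Si](C)(C)Cl
Why: Silylation of the only free hydroxyl (O15) with a group that outlasts the triethylsilyl ethers.

Step 7
Reactants: 12 tris-silyl ether
Product: 13 (2R)-3-{(2R,3R)-3-[(3-{[tert-butyl(dimethyl)silyl]oxymethyl}furan-2-yl)methyl]-2-methyloxiran-2-yl}-2-(triethylsilyloxy)propanal
Conditions: (COCl)2, DMSO, CH2Cl2, −78 °C; 12, −78 → −40 °C; Et3N, → 0 °C
Reagents that add atoms: none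
Why: Swern oxidation applied directly to the silyl ether: the unhindered primary triethylsilyl ether is cleaved by the chlorosulfonium reagent and oxidised in the same flask, the secondary TES and the TBS ether survive, and the cold amine step does not epimerise C8.

Step 8
Reactants: 13 aldehyde; 14 methyl acrylate
Product: 15 methyl (3RS,4R)-5-{(2R,3R)-3-[(3-{[tert-butyl(dimethyl)silyl]oxymethyl}furan-2-yl)methyl]-2-methyloxiran-2-yl}-3-hydroxy-2-methylidene-4-(triethylsilyloxy)pentanoate
Conditions: 14 (10 equiv), DABCO (1 equiv), MeOH (cat.), 23 °C, 3 d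
Reagents that add atoms: none
Why: Morita–Baylis–Hillman reaction of an activated α-silyloxy aldehyde brings in C11–C13; the new carbinol centre (C7) forms as a mixture that does not matter because the next step makes C7 trigonal.

Step 9
Reactants: 15 Baylis–Hillman alcohol
Product: 17 methyl (2Z,4R)-2-(bromomethyl)-5-{(2R,3R)-3-[(3-{[tert-butyl(dimethyl)silyl]oxymethyl}furan-2-yl)methyl]-2-methyloxiran-2-yl}-4-(triethylsilyloxy)pent-2-enoate, via allylic mesylate 16 (not isolated)
Conditions: MeSO2Cl, Et3N, CH2Cl2, −40 °C; LiBr, THF, −40 → 0 °C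
Reagents that add atoms: lithium bromide, [Li+].[Br-]
Why: Mesylation then SN2′ displacement by bromide transposes the allylic system to the thermodynamically preferred (Z)-2-(bromomethyl)enoate under neutral conditions that spare the furan and the epoxide.

Step 10
Reactants: 17 furyl allylic bromide
Product: 18 methyl (2Z,4R)-2-(bromomethyl)-5-{(2R,3R)-3-[(3Z)-3-{[tert-butyl(dimethyl)silyl]oxymethyl}-2,5-dioxopent-3-en-1-yl]-2-methyloxiran-2-yl}-4-(triethylsilyloxy)pent-2-enoate
Conditions: NBS (1.05 equiv), NaHCO3, acetone–H2O (10:1), −20 °C, 20 min; used at once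
Reagents that add atoms: water, O
Why: Oxidative furan ring opening (bromonium attack, water addition, ring fragmentation) releases the cis-enedicarbonyl, so the furan ring geometry becomes the 4Z olefin, C6 appears as the aldehyde and C3 as a ketone, and the electron-poor enoate and the allylic bromide are untouched.

Step 11
Reactants: 18 bromo ester oxo-enal
Product: 19 (1R,6R,7S,8R,10R,4Z)-15-(tert-butyldimethylsilyloxy)-1,10-epoxy-3-oxo-8-(triethylsilyloxy)germacra-4,11(13)-dien-12,6-olide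
Conditions: CrCl2 (10 equiv), THF–DMF (3:1), 18 added over 12 h (final 0.002 M), 23 °C; H2O
Reagents that add atoms: none
Why: Nozaki–Hiyama chromium Barbier allylation with in-flask lactonization: CrCl2 converts the allylic bromide into an allylchromium that attacks only the aldehyde (closure onto the ketone would need a seven-membered ring with a trans-fused epoxide), the chair-like transition state inside the forming ten-membered ring is expected to hold C9 in the allyl plane with the aldehyde anti to the C8 silyloxy group and the Z-alkenyl chain equatorial, which would set C7 and C6 as the 6,7-trans pair, and the trivalent chromium alkoxide then closes onto the methyl ester, so the carbocycle and the γ-lactone form in the same operation.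

Step 12
Reactants: 19 macrocyclic keto-lactone
Product: 20 (1R,6R,7R,8R,10R,4Z)-15-(tert-butyldimethylsilyloxy)-1,10-epoxy-8-hydroxy-3-oxogermacra-4,11(13)-dien-12,6-olide
Conditions: HF·pyridine, pyridine, THF, 0 °C
Reagents that add atoms: none
Why: Selective fluoride desilylation: the secondary triethylsilyl ether is cleaved well before the primary TBS ether, and the pyridine buffer protects the epoxide and the β,γ-epoxy ketone.

Step 13
Reactants: 20 C8 alcohol; 21 (S)-2-methylbutanoic acid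
Product: 22 (1R,6R,7R,8R,10R,4Z)-15-(tert-butyldimethylsilyloxy)-1,10-epoxy-8-[(2S)-2-methylbutanoyloxy]-3-oxogermacra-4,11(13)-dien-12,6-olide
Conditions: DCC, DMAP (0.1 equiv), CH2Cl2, 0 → 23 °C
Reagents that add atoms: none
Why: Steglich esterification of the only free hydroxyl (C3 is still a ketone, O15 is silylated), with carbodiimide activation at low temperature so that the α-stereocentre of the acid is not racemised.

Step 14
Reactants: 22 keto ester
Product: 23 (1R,3S,6R,7R,8R,10R,4Z)-15-(tert-butyldimethylsilyloxy)-1,10-epoxy-3-hydroxy-8-[(2S)-2-methylbutanoyloxy]germacra-4,11(13)-dien-12,6-olide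
Conditions: (R)-2-methyl-CBS-oxazaborolidine (0.5 equiv), catecholborane (1.5 equiv), toluene–CH2Cl2, −78 °C; pH 7 buffer
Reagents that add atoms: none
Why: Corey–Bakshi–Shibata reduction: the oxazaborolidine–borane complex binds the enone carbonyl anti to the larger alkenyl arm and delivers hydride 1,2, the (R)-catalyst giving the 3S allylic alcohol, while the α-methylene lactone, the ester and the epoxide are inert at −78 °C.

Step 15
Reactants: 23 silyl ether
Product: 24 CNP0267576.2, (1R,3S,6R,7R,8R,10R,4Z)-1,10-epoxy-3,15-dihydroxy-8-[(2S)-2-methylbutanoyloxy]germacra-4,11(13)-dien-12,6-olide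
Conditions: HF·pyridine, pyridine, THF, 0 → 23 °C
Reagents that add atoms: none
Why: Fluoride desilylation of the primary allylic TBS ether under pyridine-buffered conditions that leave the epoxide, the ester and the α-methylene lactone intact.

**Compound list**
1 | (S)-glycidol, (2S)-oxiran-2-ylmethanol | OC[C@H]1CO1 | starting material
2 | (2R)-pent-4-yne-1,2-diol | C#CC[C@@H](O)CO | intermediate
3 | (4R)-4,5-bis(triethylsilyloxy)pent-1-yne | C#CC[C@@H](O[Si](CC)(CC)CC)CO[Si](CC)(CC)CC | intermediate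
4 | dimethyl[(1E,4R)-2-methyl-4,5-bis(triethylsilyloxy)pent-1-en-1-yl]alane | C[Al](C)/C=C(\C)C[C@@H](O[Si](CC)(CC)CC)CO[Si](CC)(CC)CC | intermediate (not isolated)
5 | lithium butyl(dimethyl)[(1E,4R)-2-methyl-4,5-bis(triethylsilyloxy)pent-1-en-1-yl]alanate | [Li+].CCCC[Al-](C)(C)/C=C(\C)C[C@@H](O[Si](CC)(CC)CC)CO[Si](CC)(CC)CC | intermediate (not isolated)
6 | (2E,5R)-3-methyl-5,6-bis(triethylsilyloxy)hex-2-en-1-ol | OC/C=C(\C)C[C@@H](O[Si](CC)(CC)CC)CO[Si](CC)(CC)CC | intermediate
7 | {(2R,3R)-3-[(2R)-2,3-bis(triethylsilyloxy)propyl]-3-methyloxiran-2-yl}methanol | OC[C@H]1O[C@]1(C)C[C@@H](O[Si](CC)(CC)CC)CO[Si](CC)(CC)CC | intermediate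
8 | furan-3-ylmethanol | OCc1ccoc1 | starting material
9 | {(2R,3R)-3-[(2R)-2,3-bis(triethylsilyloxy)propyl]-3-methyloxiran-2-yl}methyl trifluoromethanesulfonate | FC(F)(F)S(=O)(=O)OC[C@H]1O[C@]1(C)C[C@@H](O[Si](CC)(CC)CC)CO[Si](CC)(CC)CC | intermediate (not isolated)
10 | 2-lithio-3-(lithiooxymethyl)furan | [Li]OCc1ccoc1[Li] | intermediate (not isolated)
11 | [2-({(2R,3R)-3-[(2R)-2,3-bis(triethylsilyloxy)propyl]-3-methyloxiran-2-yl}methyl)furan-3-yl]methanol | OCc1ccoc1C[C@H]1O[C@]1(C)C[C@@H](O[Si](CC)(CC)CC)CO[Si](CC)(CC)CC | intermediate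
12 | tert-butyl{[2-({(2R,3R)-3-[(2R)-2,3-bis(triethylsilyloxy)propyl]-3-methyloxiran-2-yl}methyl)furan-3-yl]methoxy}dimethylsilane | CC(C)(C)[Si](C)(C)OCc1ccoc1C[C@H]1O[C@]1(C)C[C@@H](O[Si](CC)(CC)CC)CO[Si](CC)(CC)CC | intermediate
13 | (2R)-3-{(2R,3R)-3-[(3-{[tert-butyl(dimethyl)silyl]oxymethyl}furan-2-yl)methyl]-2-methyloxiran-2-yl}-2-(triethylsilyloxy)propanal | CC(C)(C)[Si](C)(C)OCc1ccoc1C[C@H]1O[C@]1(C)C[C@@H](O[Si](CC)(CC)CC)C=O | intermediate
14 | methyl acrylate | C=CC(=O)OC | starting material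
15 | methyl (3RS,4R)-5-{(2R,3R)-3-[(3-{[tert-butyl(dimethyl)silyl]oxymethyl}furan-2-yl)methyl]-2-methyloxiran-2-yl}-3-hydroxy-2-methylidene-4-(triethylsilyloxy)pentanoate (both C3 epimers) | CC(C)(C)[Si](C)(C)OCc1ccoc1C[C@H]1O[C@]1(C)C[C@@H](O[Si](CC)(CC)CC)C(O)C(=C)C(=O)OC | intermediate
16 | 3-methanesulfonate of 15 | CC(C)(C)[Si](C)(C)OCc1ccoc1C[C@H]1O[C@]1(C)C[C@@H](O[Si](CC)(CC)CC)C(OS(C)(=O)=O)C(=C)C(=O)OC | intermediate (not isolated)
17 | methyl (2Z,4R)-2-(bromomethyl)-5-{(2R,3R)-3-[(3-{[tert-butyl(dimethyl)silyl]oxymethyl}furan-2-yl)methyl]-2-methyloxiran-2-yl}-4-(triethylsilyloxy)pent-2-enoate | CC(C)(C)[Si](C)(C)OCc1ccoc1C[C@H]1O[C@]1(C)C[C@@H](O[Si](CC)(CC)CC)/C=C(\CBr)C(=O)OC | intermediate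
18 | methyl (2Z,4R)-2-(bromomethyl)-5-{(2R,3R)-3-[(3Z)-3-{[tert-butyl(dimethyl)silyl]oxymethyl}-2,5-dioxopent-3-en-1-yl]-2-methyloxiran-2-yl}-4-(triethylsilyloxy)pent-2-enoate | CC(C)(C)[Si](C)(C)OC/C(=C/C=O)C(=O)C[C@H]1O[C@]1(C)C[C@@H](O[Si](CC)(CC)CC)/C=C(\CBr)C(=O)OC | intermediate
19 | (1R,6R,7S,8R,10R,4Z)-15-(tert-butyldimethylsilyloxy)-1,10-epoxy-3-oxo-8-(triethylsilyloxy)germacra-4,11(13)-dien-12,6-olide (7S only through the rank of the silyl ether; spatially as C7 of 24) | C=C1C(=O)O[C@@H]2/C=C(/CO[Si](C)(C)C(C)(C)C)C(=O)C[C@H]3O[C@]3(C)C[C@@H](O[Si](CC)(CC)CC)[C@@H]12 | intermediate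
20 | (1R,6R,7R,8R,10R,4Z)-15-(tert-butyldimethylsilyloxy)-1,10-epoxy-8-hydroxy-3-oxogermacra-4,11(13)-dien-12,6-olide | C=C1C(=O)O[C@@H]2/C=C(/CO[Si](C)(C)C(C)(C)C)C(=O)C[C@H]3O[C@]3(C)C[C@@H](O)[C@@H]12 | intermediate
21 | (S)-2-methylbutanoic acid | CC[C@H](C)C(=O)O | starting material
22 | (1R,6R,7R,8R,10R,4Z)-15-(tert-butyldimethylsilyloxy)-1,10-epoxy-8-[(2S)-2-methylbutanoyloxy]-3-oxogermacra-4,11(13)-dien-12,6-olide | C=C1C(=O)O[C@@H]2/C=C(/CO[Si](C)(C)C(C)(C)C)C(=O)C[C@H]3O[C@]3(C)C[C@@H](OC(=O)[C@@H](C)CC)[C@@H]12 | intermediate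
23 | (1R,3S,6R,7R,8R,10R,4Z)-15-(tert-butyldimethylsilyloxy)-1,10-epoxy-3-hydroxy-8-[(2S)-2-methylbutanoyloxy]germacra-4,11(13)-dien-12,6-olide | C=C1C(=O)O[C@@H]2/C=C(/CO[Si](C)(C)C(C)(C)C)[C@@H](O)C[C@H]3O[C@]3(C)C[C@@H](OC(=O)[C@@H](C)CC)[C@@H]12 | intermediate
24 | CNP0267576.2, (1R,3S,6R,7R,8R,10R,4Z)-1,10-epoxy-3,15-dihydroxy-8-[(2S)-2-methylbutanoyloxy]germacra-4,11(13)-dien-12,6-olide | C=C1C(=O)O[C@@H]2/C=C(/CO)[C@@H](O)C[C@H]3O[C@]3(C)C[C@@H](OC(=O)[C@@H](C)CC)[C@@H]12 | target

**Totals**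
Total step count: 15. Longest linear sequence: 15 steps (1 → 24); 8, 14 and 21 are bought and enter directly.

**Steps most likely to fail**

Step 11 (ring closure). The slow ten-membered closure competes with oligomerization, divalent chromium may reduce the electron-poor ene-dione, and the facial outcome rests on ring constraints rather than on a proven model. Fallback: set out from 17 and remove the triethylsilyl group (HF·pyridine, pyridine, THF, 0 °C) to give the hydroxy bromo ester F1. Open the furan as in step 10 to the hydroxy oxo-enal F2. Cyclise F2 with indium powder (zerovalent indium) in DMF–THF at high dilution. The free C8 hydroxyl binds indium and steers the allyl transfer (hydroxyl-directed indium Barbier allylation), indium does not reduce the ene-dione, and only the newly formed indium alkoxide at C6 attacks the ester. This gives 20 directly, so the route is rejoined at 20 and step 12 falls away.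

Step 13 (acylation on the keto stage). The hindered C8 hydroxyl must be esterified while a base-sensitive β,γ-epoxy enone and a neighbouring lactone are present; DMAP could trigger epoxide opening by enolization or lactone migration. Fallback: set out from 19 and reduce the ketone first, with (R)-2-methyl-CBS-oxazaborolidine and catecholborane, to the C3 alcohol F3. Silylate it (t-BuMe2SiOTf, 2,6-lutidine) to the C3 TBS ether F4. Cleave the triethylsilyl ether (HF·pyridine, pyridine, 0 °C) to the C8 alcohol F5, and esterify with 21 (DCC, DMAP) to the bis-TBS ester F6. Removal of both TBS groups (HF·pyridine, pyridine) leads straight to 24, where the route is rejoined.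

Step 14 (C3 configuration). The conformation of the macrocycle may override the catalyst and give mainly the 3R alcohol. Fallback: set out from 22 and reduce under substrate control (NaBH4, CeCl3·7H2O, MeOH–THF, −78 °C, Luche conditions). If this gives the 3R alcohol F7, invert it by a Mitsunobu reaction with chloroacetic acid (PPh3, DIAD) to the 3S chloroacetate F8. Remove the chloroacetyl group with thiourea and NaHCO3 in EtOH; this spares the 2-methylbutanoate and the lactone and comes back to the route at 23.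

Further compounds
F1 | step 11 | methyl (2Z,4R)-2-(bromomethyl)-5-{(2R,3R)-3-[(3-{[tert-butyl(dimethyl)silyl]oxymethyl}furan-2-yl)methyl]-2-methyloxiran-2-yl}-4-hydroxypent-2-enoate | CC(C)(C)[Si](C)(C)OCc1ccoc1C[C@H]1O[C@]1(C)C[C@@H](O)/C=C(\CBr)C(=O)OC
F2 | step 11 | methyl (2Z,4R)-2-(bromomethyl)-5-{(2R,3R)-3-[(3Z)-3-{[tert-butyl(dimethyl)silyl]oxymethyl}-2,5-dioxopent-3-en-1-yl]-2-methyloxiran-2-yl}-4-hydroxypent-2-enoate | CC(C)(C)[Si](C)(C)OC/C(=C/C=O)C(=O)C[C@H]1O[C@]1(C)C[C@@H](O)/C=C(\CBr)C(=O)OC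
F3 | step 13 | (1R,3S,6R,7S,8R,10R,4Z)-15-(tert-butyldimethylsilyloxy)-1,10-epoxy-3-hydroxy-8-(triethylsilyloxy)germacra-4,11(13)-dien-12,6-olide | C=C1C(=O)O[C@@H]2/C=C(/CO[Si](C)(C)C(C)(C)C)[C@@H](O)C[C@H]3O[C@]3(C)C[C@@H](O[Si](CC)(CC)CC)[C@@H]12
F4 | step 13 | (1R,3S,6R,7S,8R,10R,4Z)-3,15-bis(tert-butyldimethylsilyloxy)-1,10-epoxy-8-(triethylsilyloxy)germacra-4,11(13)-dien-12,6-olide | C=C1C(=O)O[C@@H]2/C=C(/CO[Si](C)(C)C(C)(C)C)[C@@H](O[Si](C)(C)C(C)(C)C)C[C@H]3O[C@]3(C)C[C@@H](O[Si](CC)(CC)CC)[C@@H]12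
F5 | step 13 | (1R,3S,6R,7R,8R,10R,4Z)-3,15-bis(tert-butyldimethylsilyloxy)-1,10-epoxy-8-hydroxygermacra-4,11(13)-dien-12,6-olide | C=C1C(=O)O[C@@H]2/C=C(/CO[Si](C)(C)C(C)(C)C)[C@@H](O[Si](C)(C)C(C)(C)C)C[C@H]3O[C@]3(C)C[C@@H](O)[C@@H]12
F6 | step 13 | (1R,3S,6R,7R,8R,10R,4Z)-3,15-bis(tert-butyldimethylsilyloxy)-1,10-epoxy-8-[(2S)-2-methylbutanoyloxy]germacra-4,11(13)-dien-12,6-olide | C=C1C(=O)O[C@@H]2/C=C(/CO[Si](C)(C)C(C)(C)C)[C@@H](O[Si](C)(C)C(C)(C)C)C[C@H]3O[C@]3(C)C[C@@H](OC(=O)[C@@H](C)CC)[C@@H]12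
F7 | step 14 | (1R,3R,6R,7R,8R,10R,4Z)-15-(tert-butyldimethylsilyloxy)-1,10-epoxy-3-hydroxy-8-[(2S)-2-methylbutanoyloxy]germacra-4,11(13)-dien-12,6-olide | C=C1C(=O)O[C@@H]2/C=C(/CO[Si](C)(C)C(C)(C)C)[C@H](O)C[C@H]3O[C@]3(C)C[C@@H](OC(=O)[C@@H](C)CC)[C@@H]12
F8 | step 14 | (1R,3S,6R,7R,8R,10R,4Z)-15-(tert-butyldimethylsilyloxy)-3-(chloroacetyloxy)-1,10-epoxy-8-[(2S)-2-methylbutanoyloxy]germacra-4,11(13)-dien-12,6-olide | C=C1C(=O)O[C@@H]2/C=C(/CO[Si](C)(C)C(C)(C)C)[C@@H](OC(=O)CCl)C[C@H]3O[C@]3(C)C[C@@H](OC(=O)[C@@H](C)CC)[C@@H]12
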